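Read this flask as a pipe: solid reagent dissolves into partner, and I take it that each partner leaves as one product.

all flasks: substrate 10 mM; initiator 0.92 mM
- Monday's: solid reagent 7 mM; scavenger 5 mM; run made earlier
- Wednesday's: solid reagent 7 mM; scavenger 20 mM; run made earlier
- flask: solid reagent 7.00 mM; scavenger 10.0 mM; time 15 h

| run | time / h | product / % |
|---|---|---|
| Monday's | 0.667 | 0 |
| Monday's | 2.00 | 1.3 |
| Monday's | 3.00 | 0.5 |
| Monday's | 5.00 | 2.9 |
| Monday's | 8.00 | 4.9 |
| Monday's | 10.0 | 4.8 |
| Monday's | 12.0 | 6.4 |
| Wednesday's | 1.00 | 0.7 |
| Wednesday's | 1.33 | 0.5 |
| Wednesday's | 2.00 | 0.6 |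
| Wednesday's | 3.00 | 1.0 |
| Wednesday's | 5.00 | 2.0 |
| Wednesday's | 8.00 | 4.3 |
| Wednesday's | 12.0 | 5.7 |

(standard deviation of a reading: 0.5 percentage points)

- as a solid, counted per litre of solution: solid reagent
- the numbers in the tables scatter by 0.5 percentage points (one standard deviation)
- at the start none of the solid reagent is in solution
- partner is what solid reagent becomes in solution

1. amount of product at 15 h, in percent of the substrate charged
2. concentration of partner in solution at 15 h, in percent of saturation

Monday's run, with 5 mM of scavenger, reads 6.4% at 12.0 h, and Wednesday's, with 20 mM, reads 5.7%. That gap of 0.7 percentage points stands against a scatter of 0.5 points in each reading, so I average them. This gives the throughput F, the amount per hour passing through the solution into product: 0.0504 mM h⁻¹.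

Two extreme flasks can be reckoned in the head. In one, solid stays on hand and product climbs along the line F times time, to 7.56% at 15 h. In the other, the whole solid charge, the limiting reagent, has become product, a ceiling of 70.0%. My estimate of the solid's running-out time, charge over F, is 139 h. The asked time is shorter than that, so I commit to the line. The runs read product and not partner, so I give no partner level of my own.

The forecast gives 7.5% of product and 90% of saturation: “Near-zero-order behaviour after a short lag suggests the solid quickly brings the partner close to saturation”.

The flask gives 8.16% and 61.3%.

    solid reagent ⇌ partner, rate k1*(cs1 - [partner]) while solid is left; crystals form when [partner] > cs1 (solubility = 0.490 mM, k = 9.00 × 10⁻⁵ s⁻¹)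
    partner + released group ⇌ idle adduct, settled at all times (K = 55.0 L mol⁻¹)
    substrate + initiating radical → capped initiator + first chain carrier (k = 3.70 × 10⁵ L mol⁻¹ s⁻¹)
    2 second chain carrier → ended chains A (k = 1.30 × 10⁹ L mol⁻¹ s⁻¹)
    2 first chain carrier → ended chains B (k = 3.60 × 10⁶ L mol⁻¹ s⁻¹)
    partner + first chain carrier → product + second chain carrier (k = 2500 L mol⁻¹ s⁻¹)
    scavenger + released group → scavenged by-product (k = 0.160 L mol⁻¹ s⁻¹)
    substrate + second chain carrier → released group + first chain carrier (k = 11000 L mol⁻¹ s⁻¹)
    initiator → 2 initiating radical (k = 2.30 × 10⁻⁶ s⁻¹)

The solid's feed into a solution free of partner, its dissolving constant times the saturation level, is 0.159 mM h⁻¹, and my F is a third of that. A steady level at which feed matches F therefore lies at 68.3% of saturation, against 61.3% in the flask. In the neighbour flask with 1.8 mM of solid, the same estimate of the running-out time is 35.7 h, still longer than the asked time, and that flask gave 8.16% of product with 38.0% of its solid left.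

The numbers in the tables come from a simulation on assumed constants, and the scatter is random.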